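**Retrosynthetic overview**

1. The last disconnections are the three MOM ethers and then the C2–aryl bond: ring B and the (2S) centre come from a rhodium-catalysed enantioselective 1,4-addition of a 3,4-dioxygenated arylboronic acid to a 6-farnesyl-5-hydroxychromone.
2. The key disconnection is C1''–C2'' of the side chain (benzylic CH2 to vinylic CH): a C14 (E)-alkenylboronic acid is joined to a 5-hydroxy-6-(hydroxymethyl)chromone through a temporary six-membered cyclic boronate, which opens with transfer of the alkenyl group from boron to C1''.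
3. The enabling feature is that C1'' sits on C6 of ring A, between the phenolic oxygens O5 and O7 and para to the ring oxygen O1. Its C–O bond therefore ionises to an ortho-quinone methide (C5=O, C6=C1''), the neighbouring 5-OH holds the boron that carries the alkenyl group, and the heterodiene O5=C5–C6=C1'' is s-cis.
4. C1'' is placed at C6 by iodination ortho to the free 5-OH of a 7-O-MOM chromone, followed by Stille hydroxymethylation. The alkenylboron fragment comes from (E)-geranylacetone via the terminal alkyne and a syn-carboalumination that sets the C2''=C3'' geometry.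
5. Ring order: rings A and C are bought together as 5,7-dihydroxychromone and no ring of the target is closed; the temporary dioxaborinine forms and opens in the key step, and ring B is attached afterwards.

Key step: step 7

Remark: the side chain is taken as (2E,6E) and C2 as (S), as drawn, with side-chain atoms numbered C1'', C2'', C3'' from the ring; the (S)-ligand in step 10 is the one predicted by the quadrant model, and its antipode would be used if the first run shows the opposite sense.

**Route**

Step 1
Reactants: 1 (5E)-6,10-dimethylundeca-5,9-dien-2-one ((E)-geranylacetone)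
Product: 3 (5E)-6,10-dimethylundeca-5,9-dien-1-yne, via enol phosphate 2 (not isolated)
Conditions: LDA (1.05 equiv), THF, −78 °C; ClP(O)(OEt)2, −78 → 23 °C; then LDA (2.3 equiv), THF, −78 → 23 °C; H2O
Reagents that add atoms: none
Why: Kinetic deprotonation on the methyl side and O-phosphorylation give the terminal enol phosphate, from which excess LDA eliminates diethyl phosphate to the acetylide (Negishi conversion of a methyl ketone into a terminal alkyne), a sequence that leaves the (E)-trisubstituted alkene untouched.

Step 2
Reactants: 3 (5E)-6,10-dimethylundeca-5,9-dien-1-yne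
Product: 5 (1E,5E)-1-iodo-2,6,10-trimethylundeca-1,5,9-triene, via alkenylalane 4 (not isolated)
Conditions: Me3Al (2 equiv), Cp2ZrCl2 (0.25 equiv), CH2Cl2, 0 → 23 °C; then I2, THF, −30 → 0 °C
Reagents that add atoms: trimethylaluminium C[Al](C)C; iodine II
Why: Zirconium-catalysed carboalumination (Negishi) adds methyl and aluminium syn across the terminal alkyne with aluminium at the terminal carbon, and iodinolysis of the C–Al bond with retention gives the (1E)-iodide, so that the geometry of the future C2''=C3'' bond is set here while the trisubstituted alkenes do not react.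

Step 3
Reactants: 5 (1E,5E)-1-iodo-2,6,10-trimethylundeca-1,5,9-triene
Product: 8 [(1E,5E)-2,6,10-trimethylundeca-1,5,9-trien-1-yl]boronic acid, via alkenyllithium 6 (not isolated), via lithium alkenyltriisopropoxyborate 7 (not isolated)
Conditions: t-BuLi (2.1 equiv), Et2O, −78 °C; B(OiPr)3, −78 → 0 °C; aq. HCl to pH 5
Reagents that add atoms: triisopropyl borate CC(C)OB(OC(C)C)OC(C)C; water O
Why: Iodine–lithium exchange and trapping of the alkenyllithium with the borate both go with retention at the sp2 carbon, and mild acidic hydrolysis of the borate complex gives the (E)-alkenylboronic acid, which is used without storage.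

Step 4
Reactants: 9 5,7-dihydroxy-4H-chromen-4-one
Product: 10 5-hydroxy-7-(methoxymethoxy)-4H-chromen-4-one
Conditions: MOMCl (1.1 equiv), K2CO3, acetone, 0 → 23 °C
Reagents that add atoms: chloromethyl methyl ether COCCl
Why: The 5-OH is tied up in a hydrogen bond to the C4 carbonyl, so that Williamson-type alkylation with one equivalent of MOMCl takes place only at the more acidic, free 7-OH.

Step 5
Reactants: 10 5-hydroxy-7-(methoxymethoxy)-4H-chromen-4-one
Product: 11 5-hydroxy-6-iodo-7-(methoxymethoxy)-4H-chromen-4-one
Conditions: BnMe3N+ ICl2− (1.05 equiv), CaCO3, CH2Cl2/MeOH, 23 °C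
Reagents that add atoms: benzyltrimethylammonium dichloroiodate C[N+](C)(C)Cc1ccccc1.Cl[I-]Cl
Why: Electrophilic aromatic iodination with the mild dichloroiodate should go ortho to the free 5-OH, at C6 and not at C8, which is the pattern known for 5-hydroxy-7-alkoxyflavones with this reagent, while CaCO3 takes up the HCl so that the MOM acetal survives.

Step 6
Reactants: 11 5-hydroxy-6-iodo-7-(methoxymethoxy)-4H-chromen-4-one
Product: 12 5-hydroxy-6-(hydroxymethyl)-7-(methoxymethoxy)-4H-chromen-4-one
Conditions: Bu3SnCH2OH (1.5 equiv), Pd(PPh3)4 (10 mol %), 1,4-dioxane, 85 °C; aq. KF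
Reagents that add atoms: (tributylstannyl)methanol OC[Sn](CCCC)(CCCC)CCCC
Why: Stille coupling transfers the hydroxymethyl group from tin to C6 under neutral conditions that tolerate the free phenol, the acetal and the pyranone, and it makes the C6–C1'' bond at the one position that was marked by iodine.

Step 7
Reactants: 12 5-hydroxy-6-(hydroxymethyl)-7-(methoxymethoxy)-4H-chromen-4-one; 8 [(1E,5E)-2,6,10-trimethylundeca-1,5,9-trien-1-yl]boronic acid
Product: 15 5-hydroxy-7-(methoxymethoxy)-6-[(2E,6E)-3,7,11-trimethyldodeca-2,6,10-trien-1-yl]-4H-chromen-4-one, via cyclic boronate 13 (not isolated), via quinone methide borinate 14 (not isolated)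
Conditions: 8 (1.4 equiv), 4 Å MS, toluene, 23 °C; then (CF3)2CHOH as co-solvent (toluene/HFIP 3:1), 45 °C; aqueous work-up
Reagents that add atoms: none
Why: Proposed new method: boronic acid 8 condenses with the 5-OH and the 6-CH2OH of 12 to the cyclic boronate 13, whose C1''–O bond, placed ortho to O5 and O7 and para to O1 and activated by boron and by hydrogen bonding from HFIP, ionises to the ortho-quinone methide 14 (C5=O, C6=C1''H2) that stays bound through O5 to the now electron-rich, oxide-bearing boron; the alkenyl group then shifts from boron to C1'' through a six-membered chair-like transition state (B, O5, C5, C6, C1'', C2''), ring A becomes aromatic again, and water releases 15 and boric acid. The closest known reaction types are the Petasis borono-Mannich reaction of salicylaldehydes, in which a phenol-bound boronate delivers an alkenyl group to the ortho iminium carbon through the same cyclic arrangement, and the addition of alkenylboronates to ortho-quinone methides generated from 2-hydroxybenzyl alcohols or ethers, together with the known release of ortho-quinone methides from 4H-1,3,2-benzodioxaborins; what is new is the primary benzylic carbon and the fully boron-tethered, dehydrative course from a free diol. No ring of the target is closed here: the only ring that forms is the temporary six-membered dioxaborinine of 13 (by condensation), and it is opened again in the same flask. No stereocentre is made, but the (E) geometry of C2''=C3'' has to be carried over, and it should be, because the C–B bond at C2'' is replaced by the C–C bond with retention in a cyclic transfer, as in Petasis reactions of alkenylboronic acids. The selectivity that is needed is transfer to C1'' in preference to oligomerisation of 14, to its capture by the remote trisubstituted alkenes or by the MOM oxygen at C7, and to 1,4-addition to the pyranone; it is secured by the tether, which makes the transfer intramolecular, by the s-cis-locked heterodiene O5=C5–C6=C1'', and by the s-trans-locked enone O4=C4–C3=C2, which a boron held at O5 cannot reach.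

Step 8
Reactants: 16 4-bromobenzene-1,2-diol
Product: 17 4-bromo-1,2-bis(methoxymethoxy)benzene
Conditions: NaH (2.4 equiv), MOMCl (2.4 equiv), DMF, 0 → 23 °C
Reagents that add atoms: chloromethyl methyl ether COCCl
Why: Double O-alkylation of the catechol dianion (Williamson ether synthesis) protects both phenols as acetals that withstand the organolithium of step 9 and the aqueous rhodium step.

Step 9
Reactants: 17 4-bromo-1,2-bis(methoxymethoxy)benzene
Product: 20 [3,4-bis(methoxymethoxy)phenyl]boronic acid, via aryllithium 18 (not isolated), via lithium aryltriisopropoxyborate 19 (not isolated)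
Conditions: n-BuLi (1.05 equiv), THF, −78 °C; B(OiPr)3, −78 → 0 °C; aq. HCl to pH 5
Reagents that add atoms: triisopropyl borate CC(C)OB(OC(C)C)OC(C)C; water O
Why: Bromine–lithium exchange at −78 °C is faster than ortho-lithiation next to the MOM groups, and borylation followed by hydrolysis at pH 5 gives the arylboronic acid with both acetals intact.

Step 10
Reactants: 15 5-hydroxy-7-(methoxymethoxy)-6-[(2E,6E)-3,7,11-trimethyldodeca-2,6,10-trien-1-yl]-4H-chromen-4-one; 20 [3,4-bis(methoxymethoxy)phenyl]boronic acid
Product: 21 (2S)-2-[3,4-bis(methoxymethoxy)phenyl]-5-hydroxy-7-(methoxymethoxy)-6-[(2E,6E)-3,7,11-trimethyldodeca-2,6,10-trien-1-yl]-2,3-dihydro-4H-chromen-4-one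
Conditions: 20 (2.5 equiv), [Rh(OH)(cod)]2 (2.5 mol %), (S)-MeO-F12-BIPHEP (5.5 mol %), toluene/H2O (10:1), 30 °C
Reagents that add atoms: none
Why: Rhodium-catalysed asymmetric 1,4-addition of an arylboronic acid to a chromone (Hayashi–Miyaura reaction) forms the C2–aryl bond, and C2 is set by the catalyst: the aryl–rhodium complex of the (S)-bisphosphine should add to the enone face that gives (2S), by the same quadrant model that leads from 2-cyclohexenone to (S)-3-arylcyclohexanones, and the electron-poor ligand and the low temperature are chosen to suppress opening of the rhodium enolate to a chalcone.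

Step 11
Reactants: 21 (2S)-2-[3,4-bis(methoxymethoxy)phenyl]-5-hydroxy-7-(methoxymethoxy)-6-[(2E,6E)-3,7,11-trimethyldodeca-2,6,10-trien-1-yl]-2,3-dihydro-4H-chromen-4-one
Product: 22 (2S)-2-(3,4-dihydroxyphenyl)-5,7-dihydroxy-6-[(2E,6E)-3,7,11-trimethyldodeca-2,6,10-trien-1-yl]-2,3-dihydro-4H-chromen-4-one (6-farnesyl-3',4',5,7-tetrahydroxyflavanone)
Conditions: 3 M aq. HCl/MeOH (1:6), 40 °C
Reagents that add atoms: none
Why: Acid-catalysed acetal exchange with methanol cleaves the three aryl MOM ethers, a deprotection with precedent on prenylated 5,7-dihydroxyflavanones, and the low temperature and short time are meant to keep the 5-OH and 7-OH from adding to the C2''=C3'' bond and to keep C2 from epimerising by ring opening.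

**Compound list**

1 | (5E)-6,10-dimethylundeca-5,9-dien-2-one ((E)-geranylacetone) | CC(C)=CCC/C(C)=C/CCC(C)=O | starting material
2 | diethyl (5E)-6,10-dimethylundeca-1,5,9-trien-2-yl phosphate | CC(C)=CCC/C(C)=C/CCC(=C)OP(=O)(OCC)OCC | intermediate
3 | (5E)-6,10-dimethylundeca-5,9-dien-1-yne | CC(C)=CCC/C(C)=C/CCC#C | intermediate
4 | dimethyl[(1E,5E)-2,6,10-trimethylundeca-1,5,9-trien-1-yl]alane | CC(C)=CCC/C(C)=C/CC/C(C)=C/[Al](C)C | intermediate
5 | (1E,5E)-1-iodo-2,6,10-trimethylundeca-1,5,9-triene | CC(C)=CCC/C(C)=C/CC/C(C)=C/I | intermediate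
6 | [(1E,5E)-2,6,10-trimethylundeca-1,5,9-trien-1-yl]lithium | CC(C)=CCC/C(C)=C/CC/C(C)=C/[Li] | intermediate
7 | lithium triisopropoxy[(1E,5E)-2,6,10-trimethylundeca-1,5,9-trien-1-yl]borate | [Li+].CC(C)=CCC/C(C)=C/CC/C(C)=C/[B-](OC(C)C)(OC(C)C)OC(C)C | intermediate
8 | [(1E,5E)-2,6,10-trimethylundeca-1,5,9-trien-1-yl]boronic acid | CC(C)=CCC/C(C)=C/CC/C(C)=C/B(O)O | intermediate
9 | 5,7-dihydroxy-4H-chromen-4-one | O=c1ccoc2cc(O)cc(O)c12 | starting material
10 | 5-hydroxy-7-(methoxymethoxy)-4H-chromen-4-one | O=c1ccoc2cc(OCOC)cc(O)c12 | intermediate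
11 | 5-hydroxy-6-iodo-7-(methoxymethoxy)-4H-chromen-4-one | O=c1ccoc2cc(OCOC)c(I)c(O)c12 | intermediate
12 | 5-hydroxy-6-(hydroxymethyl)-7-(methoxymethoxy)-4H-chromen-4-one | O=c1ccoc2cc(OCOC)c(CO)c(O)c12 | intermediate
13 | cyclic boronate: 1,3,2-dioxaborinine fused at C5–C6 of the chromone, boron bonded to O5, to the oxygen on C1'' and to the (1E,5E)-2,6,10-trimethylundeca-1,5,9-trien-1-yl group | O=c1ccoc2cc(OCOC)c3c(OB(/C=C(C)/CC/C=C(C)/CCC=C(C)C)OC3)c12 | intermediate
14 | ortho-quinone methide borinate zwitterion (C5=O+ bound to boron, C6=C1''H2, B–O−, boron still carrying the alkenyl group) | C=C1C(OCOC)=CC2=C(C(=O)C=CO2)C1=[O+]B([O-])/C=C(C)/CC/C=C(C)/CCC=C(C)C | intermediate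
15 | 5-hydroxy-7-(methoxymethoxy)-6-[(2E,6E)-3,7,11-trimethyldodeca-2,6,10-trien-1-yl]-4H-chromen-4-one | CC(C)=CCC/C(C)=C/CC/C(C)=C/Cc1c(OCOC)cc2occc(=O)c2c1O | intermediate
16 | 4-bromobenzene-1,2-diol | Oc1ccc(Br)cc1O | starting material
17 | 4-bromo-1,2-bis(methoxymethoxy)benzene | COCOc1ccc(Br)cc1OCOC | intermediate
18 | [3,4-bis(methoxymethoxy)phenyl]lithium | [Li]c1ccc(OCOC)c(OCOC)c1 | intermediate
19 | lithium [3,4-bis(methoxymethoxy)phenyl]triisopropoxyborate | [Li+].COCOc1ccc([B-](OC(C)C)(OC(C)C)OC(C)C)cc1OCOC | intermediate
20 | [3,4-bis(methoxymethoxy)phenyl]boronic acid | COCOc1ccc(B(O)O)cc1OCOC | intermediate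
21 | (2S)-2-[3,4-bis(methoxymethoxy)phenyl]-5-hydroxy-7-(methoxymethoxy)-6-[(2E,6E)-3,7,11-trimethyldodeca-2,6,10-trien-1-yl]-2,3-dihydro-4H-chromen-4-one | CC(C)=CCC/C(C)=C/CC/C(C)=C/Cc1c(OCOC)cc2c(c1O)C(=O)C[C@@H](c1ccc(OCOC)c(OCOC)c1)O2 | intermediate
22 | (2S)-2-(3,4-dihydroxyphenyl)-5,7-dihydroxy-6-[(2E,6E)-3,7,11-trimethyldodeca-2,6,10-trien-1-yl]-2,3-dihydro-4H-chromen-4-one | CC(C)=CCC/C(C)=C/CC/C(C)=C/Cc1c(O)cc2c(c1O)C(=O)C[C@@H](c1ccc(O)c(O)c1)O2 | target

**Summary**

Total step count: 11.
Longest linear sequence: 6 steps (4, 5, 6, 7, 10, 11 from 9; the side-chain branch 1, 2, 3, 7, 10, 11 from 1 is of the same length).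

**Steps most likely to fail**

1. Step 7 (proposed new method). The benzylic C–O bond may ionise without the alkenyl group following. The quinone methide could then leave the boron and be attacked by C8 of a second molecule (oligomerisation) or by the MOM oxygen at C7. Alternatively, ionisation may not set in below the temperature at which the alkenylboronic acid is protodeboronated. The fallback forms the same C1''–C2'' bond by a known nickel-catalysed coupling of an alkenylalane with a benzylic chloride (Negishi type). It sets out from iodide 11 and alkyne 3 and comes back to the route at the target 22. The chelated 5-OH of 11 is capped with NaH and MOMCl in DMF to give 6-iodo-5,7-bis(methoxymethoxy)-4H-chromen-4-one F1. Stille hydroxymethylation as in step 6 gives 6-(hydroxymethyl)-5,7-bis(methoxymethoxy)-4H-chromen-4-one F2, which has no free ortho-OH and is no longer a quinone methide precursor. MsCl, LiCl and 2,4,6-collidine in DMF at 0 °C turn it into 6-(chloromethyl)-5,7-bis(methoxymethoxy)-4H-chromen-4-one F3, which is used at once. Alane 4, made from 3 as in step 2 and freed from excess Me3Al in vacuum, is coupled with F3 under Ni(0) catalysis (NiCl2(PPh3)2/n-BuLi, THF, 23 °C) with retention of the alkene geometry, giving 5,7-bis(methoxymethoxy)-6-[(2E,6E)-3,7,11-trimethyldodeca-2,6,10-trien-1-yl]-4H-chromen-4-one F4. F4 takes the place of 15 under the conditions of step 10 and gives (2S)-2-[3,4-bis(methoxymethoxy)phenyl]-5,7-bis(methoxymethoxy)-6-[(2E,6E)-3,7,11-trimethyldodeca-2,6,10-trien-1-yl]-2,3-dihydro-4H-chromen-4-one F5. The conditions of step 11 then remove all four MOM groups and give 22.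

2. Step 10. The 5-hydroxy-4-keto unit of 15 may bind rhodium as a β-ketophenolate and slow transmetalation, the facial selectivity on this hindered chromone may be poor, or the rhodium enolate may open by loss of the ring oxygen to a chalcone that closes again without control of C2 and on either phenol. The fallback gives up catalyst control, sets out from 15 and comes back at 21. The addition of 20 is run without a chiral ligand ([Rh(OH)(cod)]2, dioxane/H2O, 60 °C, where cod–rhodium β-ketophenolate resting states still turn over) to give racemic 2-[3,4-bis(methoxymethoxy)phenyl]-5-hydroxy-7-(methoxymethoxy)-6-[(2E,6E)-3,7,11-trimethyldodeca-2,6,10-trien-1-yl]-2,3-dihydro-4H-chromen-4-one F6. Preparative HPLC on a polysaccharide chiral phase separates it into 21 and the (2R)-enantiomer F7, which is set aside.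

3. Step 6. Transfer of the sp3 hydroxymethyl group from tin to an aryl–palladium centre flanked by two ortho oxygens may be slower than reductive loss of iodine, and at 85 °C the product may begin to condense with itself through the quinone methide. The fallback brings in the carbon at the aldehyde level, sets out from 11 and comes back at 12. Palladium-catalysed reductive carbonylation (CO 1 atm, Et3SiH, Pd(PPh3)4, Na2CO3, DMF, 70 °C) inserts the small CO ligand and gives 5-hydroxy-7-(methoxymethoxy)-4-oxo-4H-chromene-6-carbaldehyde F8, a stable salicylaldehyde. NaBH4 in THF/MeOH at −40 °C then reduces the aldehyde but not the pyranone and gives 12 at a temperature at which it does not self-condense.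

**Further compounds**

F1 | step 7 | 6-iodo-5,7-bis(methoxymethoxy)-4H-chromen-4-one | O=c1ccoc2cc(OCOC)c(I)c(OCOC)c12
F2 | step 7 | 6-(hydroxymethyl)-5,7-bis(methoxymethoxy)-4H-chromen-4-one | O=c1ccoc2cc(OCOC)c(CO)c(OCOC)c12
F3 | step 7 | 6-(chloromethyl)-5,7-bis(methoxymethoxy)-4H-chromen-4-one | O=c1ccoc2cc(OCOC)c(CCl)c(OCOC)c12
F4 | step 7 | 5,7-bis(methoxymethoxy)-6-[(2E,6E)-3,7,11-trimethyldodeca-2,6,10-trien-1-yl]-4H-chromen-4-one | CC(C)=CCC/C(C)=C/CC/C(C)=C/Cc1c(OCOC)cc2occc(=O)c2c1OCOC
F5 | step 7 | (2S)-2-[3,4-bis(methoxymethoxy)phenyl]-5,7-bis(methoxymethoxy)-6-[(2E,6E)-3,7,11-trimethyldodeca-2,6,10-trien-1-yl]-2,3-dihydro-4H-chromen-4-one | CC(C)=CCC/C(C)=C/CC/C(C)=C/Cc1c(OCOC)cc2c(c1OCOC)C(=O)C[C@@H](c1ccc(OCOC)c(OCOC)c1)O2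
F6 | step 10 | racemic 2-[3,4-bis(methoxymethoxy)phenyl]-5-hydroxy-7-(methoxymethoxy)-6-[(2E,6E)-3,7,11-trimethyldodeca-2,6,10-trien-1-yl]-2,3-dihydro-4H-chromen-4-one | CC(C)=CCC/C(C)=C/CC/C(C)=C/Cc1c(OCOC)cc2c(c1O)C(=O)CC(c1ccc(OCOC)c(OCOC)c1)O2
F7 | step 10 | (2R)-2-[3,4-bis(methoxymethoxy)phenyl]-5-hydroxy-7-(methoxymethoxy)-6-[(2E,6E)-3,7,11-trimethyldodeca-2,6,10-trien-1-yl]-2,3-dihydro-4H-chromen-4-one | CC(C)=CCC/C(C)=C/CC/C(C)=C/Cc1c(OCOC)cc2c(c1O)C(=O)C[C@H](c1ccc(OCOC)c(OCOC)c1)O2
F8 | step 6 | 5-hydroxy-7-(methoxymethoxy)-4-oxo-4H-chromene-6-carbaldehyde | O=Cc1c(OCOC)cc2occc(=O)c2c1O
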